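The cyclohexane ring is traced back to a dearomatised 2-methyl-1,4-benzoquinone monoketal: ring carbons C4 (carbinol), C5 (gem-dimethyl), C6 (side-chain stereocentre) and C1 (methylene-bearing) correspond to its carbonyl, α-methyl, β and ketal carbons. One copper-catalysed operation adds a silyl-capped butynyl Grignard reagent enantioselectively to C6 and methylates the resulting enolate at C5, giving the C6–C7 bond, the quaternary centre and the only catalyst-set stereocentre. The precursor is 4,4-dimethoxy-2-methylcyclohex-2-en-1-one, which offers a single open β-carbon. The alkyne handle is then extended twice by methylalumination (iodination and Negishi coupling, then formaldehyde capture), and the pyrone is attached by palladium-catalysed allylation.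

Key step: step 4

Numbering used below: ring carbons C1 (C=CH2), C2, C3, C4 (CHOH), C5 (CMe2), C6 (CH); side chain C7 to C15 counted from the ring towards the pyrone.

Assumption: the antipode of the ferrocenyl diphosphine that delivers the 3S ketone 8 is identified in a pilot run; step 4 is written for that antipode.

Step 1
Reactants: 1 4-methoxy-2-methylphenol
Product: 2 4,4-dimethoxy-2-methylcyclohexa-2,5-dien-1-one
Conditions: PhI(OAc)2 (1.1 equiv), MeOH, 0 °C; NaHCO3 work-up
Reagents that add atoms: methanol, CO
Why: Oxidative dearomatisation of a para-methoxyphenol by the trivalent iodine reagent gives an aryloxy-iodane that loses iodobenzene as methanol attacks the para carbon, the standard entry to quinone monoketals.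

Step 2
Reactants: 2 4,4-dimethoxy-2-methylcyclohexa-2,5-dien-1-one
Product: 3 4,4-dimethoxy-2-methylcyclohex-2-en-1-one
Conditions: H2 (1 atm), RhCl(PPh3)3 (5 mol%), toluene, rt
Reagents that add atoms: none
Why: Homogeneous catalytic hydrogenation with RhCl(PPh3)3 discriminates strongly by alkene substitution, so the CH=CH enone bond should be saturated while the methyl-bearing trisubstituted enone bond stays, as in the classical selective reduction of the disubstituted alkene of cross-conjugated cyclohexadienones; the neutral medium keeps the ketal from losing methanol.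

Step 3
Reactants: 4 (4-bromobut-1-yn-1-yl)trimethylsilane
Product: 5 [4-(trimethylsilyl)but-3-yn-1-yl]magnesium bromide
Conditions: Mg turnings (I2 crystal), Et2O, reflux then rt
Reagents that add atoms: magnesium, [Mg]
Why: Grignard formation by insertion of zerovalent magnesium into the primary C–Br bond is routine here because the silyl cap removes the acidic alkyne hydrogen, and diethyl ether is chosen because weakly coordinating ethers suit the copper-catalysed addition that follows.

Step 4
Reactants: 3 4,4-dimethoxy-2-methylcyclohex-2-en-1-one; 5 [4-(trimethylsilyl)but-3-yn-1-yl]magnesium bromide; 6 iodomethane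
Product: 8 (3S)-4,4-dimethoxy-2,2-dimethyl-3-[4-(trimethylsilyl)but-3-yn-1-yl]cyclohexan-1-one, via magnesium enolate 7 (not isolated)
Conditions: CuBr·SMe2 (5 mol%), Josiphos [1-(2-diphenylphosphinoferrocenyl)ethyldicyclohexylphosphine] (6 mol%) of the handedness that delivers (3S)-8, t-BuOMe, −78 °C, slow addition of 5 (1.3 equiv, Et2O); then 6 (5 equiv), DMPU, −78 → 0 °C
Reagents that add atoms: iodomethane (compound 6), CI
Why: The monovalent copper–diphosphine complex is transmetalated by 5 to a chiral alkylcopper–magnesium species that π-binds the enone double bond of 3, adds oxidatively at the β-carbon (ring carbon C6) to a trivalent copper σ-alkyl enolate and reductively eliminates to forge C6–C7, leaving magnesium enolate 7 with its double bond locked between C4 and C5; iodomethane, assisted by DMPU, then C-methylates C5. The closest known reaction type is the copper-catalysed enantioselective conjugate addition of Grignard reagents to cyclic enones, 2-methylcycloalkenones and quinone monoketals included, run in tandem with alkylation of the magnesium enolate. No ring is closed. The single new stereocentre C6 is set by catalyst control, the chiral pocket of the ferrocenyl diphosphine selecting one enantiotopic face of the planar, achiral enone; C5 is not stereogenic. The step needs 1,4- over 1,2-addition (secured by slow Grignard addition at −78 °C so that the copper pathway outruns the background reaction), a single β-site (the ketal carbon C1 blocks the second one, and its methoxy groups sit γ to the enolate carbon and cannot be expelled) and methylation only at C5 (the enolate is quenched before it can equilibrate, and C5 carries no hydrogen afterwards).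

Step 5
Reactants: 8 (3S)-4,4-dimethoxy-2,2-dimethyl-3-[4-(trimethylsilyl)but-3-yn-1-yl]cyclohexan-1-one
Product: 9 (1S,3S)-4,4-dimethoxy-2,2-dimethyl-3-[4-(trimethylsilyl)but-3-yn-1-yl]cyclohexan-1-ol
Conditions: NaBH4, EtOH, −20 → 0 °C; chromatography on Et3N-deactivated silica
Reagents that add atoms: none
Why: Borohydride reduction of the α,α-dimethylcyclohexanone should deliver hydride on the face anti to the C6 side chain (axial attack, the equatorial path being screened by the axial C5 methyl group), as in reductions of 4,4-dimethyl-3-keto terpenoids, so the new C4 carbinol is equatorial and cis to the chain; any C4 epimer is removed here, before C6 becomes enolisable.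

Step 6
Reactants: 9 (1S,3S)-4,4-dimethoxy-2,2-dimethyl-3-[4-(trimethylsilyl)but-3-yn-1-yl]cyclohexan-1-ol
Product: 11 (2S,4S)-4-[(tert-butyldimethylsilyl)oxy]-3,3-dimethyl-2-[4-(trimethylsilyl)but-3-yn-1-yl]cyclohexan-1-one, via silyl ether ketal 10 (not isolated)
Conditions: TBSCl, imidazole, DMAP (cat.), DMF, 40 °C; then pyridinium p-toluenesulfonate, acetone/H2O, rt
Reagents that add atoms: tert-butyldimethylsilyl chloride, CC(C)(C)[Si](C)(C)Cl; water, O
Why: Imidazole-promoted silylation protects the hindered secondary alcohol without Lewis acid that would disturb the ketal, and mild aqueous acid then hydrolyses the dimethyl ketal while leaving the silyl ether and the alkynylsilane intact (standard protection and ketal hydrolysis), the C6 chain already occupying its thermodynamically preferred equatorial position next to the new ketone.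

Step 7
Reactants: 11 (2S,4S)-4-[(tert-butyldimethylsilyl)oxy]-3,3-dimethyl-2-[4-(trimethylsilyl)but-3-yn-1-yl]cyclohexan-1-one
Product: 13 tert-butyl{[(1S,3R)-3-(but-3-yn-1-yl)-2,2-dimethyl-4-methylidenecyclohexyl]oxy}dimethylsilane, via silylalkyne 12 (not isolated)
Conditions: Ph3PCH3Br, KOtBu, THF, 0 → 50 °C; then MeOH, K2CO3, rt
Reagents that add atoms: methyltriphenylphosphonium bromide, C[P+](c1ccccc1)(c1ccccc1)c1ccccc1.[Br-]
Why: Wittig methylenation with the unstabilised ylide converts the hindered ketone into the exocyclic alkene (base-mediated equilibration at C6 favours the cis diequatorial isomer already in hand), and methanolic carbonate then cleaves the alkynyl C–Si bond selectively over the hindered silyl ether to free the terminal alkyne needed for carbometalation.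

Step 8
Reactants: 13 tert-butyl{[(1S,3R)-3-(but-3-yn-1-yl)-2,2-dimethyl-4-methylidenecyclohexyl]oxy}dimethylsilane
Product: 15 tert-butyl{[(1S,3R)-3-[(3E)-4-iodo-3-methylbut-3-en-1-yl]-2,2-dimethyl-4-methylidenecyclohexyl]oxy}dimethylsilane, via alkenylalane 14 (not isolated)
Conditions: AlMe3 (2.5 equiv), Cp2ZrCl2 (0.25 equiv), CH2Cl2, 0 °C → rt; then I2, THF, −30 → 0 °C
Reagents that add atoms: trimethylaluminium, C[Al](C)C; iodine, II
Why: Negishi zirconium-catalysed methylalumination adds methyl and aluminium syn across the terminal alkyne with methyl on the internal carbon (C9), and iodinolysis of the C–Al bond with retention should give the E-configured alkenyl iodide, the 1,1-disubstituted ring alkene and the silyl ether being inert to these reagents.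

Step 9
Reactants: 15 tert-butyl{[(1S,3R)-3-[(3E)-4-iodo-3-methylbut-3-en-1-yl]-2,2-dimethyl-4-methylidenecyclohexyl]oxy}dimethylsilane; 5 [4-(trimethylsilyl)but-3-yn-1-yl]magnesium bromide (second portion of the solution from step 3)
Product: 18 tert-butyl{[(1S,3R)-2,2-dimethyl-4-methylidene-3-[(3E)-3-methyloct-3-en-7-yn-1-yl]cyclohexyl]oxy}dimethylsilane, via organozinc bromide 16 (not isolated), via silylated enyne 17 (not isolated)
Conditions: 5 (2 equiv), ZnBr2, THF, 0 °C; then 15, Pd(PPh3)4 (3 mol%), THF, rt; then MeOH, K2CO3, rt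
Reagents that add atoms: none
Why: Negishi cross-coupling of the alkenyl iodide with the homopropargylzinc reagent runs through oxidative addition to zerovalent palladium, transmetalation and reductive elimination with retention of alkene geometry (β-hydride loss from homopropargylzinc partners is slow), forming C10–C11, and methanolic carbonate again unmasks the terminal alkyne.

Step 10
Reactants: 18 tert-butyl{[(1S,3R)-2,2-dimethyl-4-methylidene-3-[(3E)-3-methyloct-3-en-7-yn-1-yl]cyclohexyl]oxy}dimethylsilane; 19 formaldehyde (used as paraformaldehyde)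
Product: 21 (2E,6E)-9-{(1R,3S)-3-[(tert-butyldimethylsilyl)oxy]-2,2-dimethyl-6-methylidenecyclohexyl}-3,7-dimethylnona-2,6-dien-1-ol, via alkenylalane 20 (not isolated)
Conditions: AlMe3 (2.5 equiv), Cp2ZrCl2 (0.25 equiv), CH2Cl2, 0 °C → rt; then (CH2O)n, THF, 0 °C → rt
Reagents that add atoms: trimethylaluminium, C[Al](C)C; formaldehyde (compound 19), C=O
Why: A second Negishi methylalumination sets the C13=C14 alkene with E geometry by syn addition, and the alkenylalane adds to monomeric formaldehyde released from paraformaldehyde to install C15 as the primary allylic alcohol.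

Step 11
Reactants: 21 (2E,6E)-9-{(1R,3S)-3-[(tert-butyldimethylsilyl)oxy]-2,2-dimethyl-6-methylidenecyclohexyl}-3,7-dimethylnona-2,6-dien-1-ol
Product: 22 (2E,6E)-9-{(1R,3S)-3-[(tert-butyldimethylsilyl)oxy]-2,2-dimethyl-6-methylidenecyclohexyl}-3,7-dimethylnona-2,6-dien-1-yl methyl carbonate
Conditions: ClCO2Me, pyridine, CH2Cl2, 0 °C
Reagents that add atoms: methyl chloroformate, COC(=O)Cl
Why: Acylation of the primary allylic alcohol with a chloroformate gives the mixed carbonate, a leaving group that ionises under neutral conditions and releases its own base in the next step.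

Step 12
Reactants: 22 (2E,6E)-9-{(1R,3S)-3-[(tert-butyldimethylsilyl)oxy]-2,2-dimethyl-6-methylidenecyclohexyl}-3,7-dimethylnona-2,6-dien-1-yl methyl carbonate; 23 4-hydroxy-6-methyl-2H-pyran-2-one (2 equiv)
Product: 24 3-[(2E,6E)-9-{(1R,3S)-3-[(tert-butyldimethylsilyl)oxy]-2,2-dimethyl-6-methylidenecyclohexyl}-3,7-dimethylnona-2,6-dien-1-yl]-4-hydroxy-6-methyl-2H-pyran-2-one
Conditions: Pd(PPh3)4 (5 mol%), THF, 50 °C
Reagents that add atoms: none
Why: In this Tsuji–Trost allylation zerovalent palladium ionises the carbonate to a π-allyl complex and methoxide, which deprotonates the acidic pyrone, and the soft pyronate should attack the unsubstituted allyl terminus (C15) through pyrone carbon 3, any O-allyl ether being re-ionised and funnelled to the C-allylated product, while the E geometry at C13=C14 should persist because syn/anti exchange would need a tertiary σ-allyl palladium species.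

Step 13
Reactants: 24 3-[(2E,6E)-9-{(1R,3S)-3-[(tert-butyldimethylsilyl)oxy]-2,2-dimethyl-6-methylidenecyclohexyl}-3,7-dimethylnona-2,6-dien-1-yl]-4-hydroxy-6-methyl-2H-pyran-2-one
Product: 25 sartorypyrone D, 4-hydroxy-3-[(2E,6E)-9-[(1R,3S)-3-hydroxy-2,2-dimethyl-6-methylidenecyclohexyl]-3,7-dimethylnona-2,6-dien-1-yl]-6-methyl-2H-pyran-2-one
Conditions: Bu4NF, THF, 50 °C; aqueous work-up at pH 4
Reagents that add atoms: none
Why: Fluoride-induced desilylation frees the C4 hydroxyl under basic conditions that the pyronate, the exocyclic alkene and the trisubstituted alkenes tolerate, and it touches neither stereocentre.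

Compound list
1 | 4-methoxy-2-methylphenol | COc1ccc(O)c(C)c1 | starting material
2 | 4,4-dimethoxy-2-methylcyclohexa-2,5-dien-1-one | COC1(OC)C=CC(=O)C(C)=C1 | intermediate
3 | 4,4-dimethoxy-2-methylcyclohex-2-en-1-one | COC1(OC)CCC(=O)C(C)=C1 | intermediate
4 | (4-bromobut-1-yn-1-yl)trimethylsilane | C[Si](C)(C)C#CCCBr | starting material
5 | [4-(trimethylsilyl)but-3-yn-1-yl]magnesium bromide | C[Si](C)(C)C#CCC[Mg]Br | intermediate
6 | iodomethane | CI | starting material
7 | bromomagnesium (3S)-4,4-dimethoxy-2-methyl-3-[4-(trimethylsilyl)but-3-yn-1-yl]cyclohex-1-en-1-olate | COC1(OC)CCC(O[Mg]Br)=C(C)[C@@H]1CCC#C[Si](C)(C)C | intermediate (not isolated)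
8 | (3S)-4,4-dimethoxy-2,2-dimethyl-3-[4-(trimethylsilyl)but-3-yn-1-yl]cyclohexan-1-one | COC1(OC)CCC(=O)C(C)(C)[C@@H]1CCC#C[Si](C)(C)C | intermediate
9 | (1S,3S)-4,4-dimethoxy-2,2-dimethyl-3-[4-(trimethylsilyl)but-3-yn-1-yl]cyclohexan-1-ol | COC1(OC)CC[C@H](O)C(C)(C)[C@@H]1CCC#C[Si](C)(C)C | intermediate
10 | tert-butyl{[(1S,3S)-4,4-dimethoxy-2,2-dimethyl-3-[4-(trimethylsilyl)but-3-yn-1-yl]cyclohexyl]oxy}dimethylsilane | COC1(OC)CC[C@H](O[Si](C)(C)C(C)(C)C)C(C)(C)[C@@H]1CCC#C[Si](C)(C)C | intermediate (not isolated)
11 | (2S,4S)-4-[(tert-butyldimethylsilyl)oxy]-3,3-dimethyl-2-[4-(trimethylsilyl)but-3-yn-1-yl]cyclohexan-1-one | O=C1CC[C@H](O[Si](C)(C)C(C)(C)C)C(C)(C)[C@@H]1CCC#C[Si](C)(C)C | intermediate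
12 | tert-butyl{[(1S,3R)-2,2-dimethyl-4-methylidene-3-[4-(trimethylsilyl)but-3-yn-1-yl]cyclohexyl]oxy}dimethylsilane | C=C1CC[C@H](O[Si](C)(C)C(C)(C)C)C(C)(C)[C@@H]1CCC#C[Si](C)(C)C | intermediate (not isolated)
13 | tert-butyl{[(1S,3R)-3-(but-3-yn-1-yl)-2,2-dimethyl-4-methylidenecyclohexyl]oxy}dimethylsilane | C=C1CC[C@H](O[Si](C)(C)C(C)(C)C)C(C)(C)[C@@H]1CCC#C | intermediate
14 | [(1E)-4-{(1R,3S)-3-[(tert-butyldimethylsilyl)oxy]-2,2-dimethyl-6-methylidenecyclohexyl}-2-methylbut-1-en-1-yl]dimethylalane | C=C1CC[C@H](O[Si](C)(C)C(C)(C)C)C(C)(C)[C@@H]1CC/C(C)=C/[Al](C)C | intermediate (not isolated)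
15 | tert-butyl{[(1S,3R)-3-[(3E)-4-iodo-3-methylbut-3-en-1-yl]-2,2-dimethyl-4-methylidenecyclohexyl]oxy}dimethylsilane | C=C1CC[C@H](O[Si](C)(C)C(C)(C)C)C(C)(C)[C@@H]1CC/C(C)=C/I | intermediate
16 | [4-(trimethylsilyl)but-3-yn-1-yl]zinc bromide | C[Si](C)(C)C#CCC[Zn]Br | intermediate (not isolated)
17 | tert-butyl{[(1S,3R)-2,2-dimethyl-4-methylidene-3-[(3E)-3-methyl-8-(trimethylsilyl)oct-3-en-7-yn-1-yl]cyclohexyl]oxy}dimethylsilane | C=C1CC[C@H](O[Si](C)(C)C(C)(C)C)C(C)(C)[C@@H]1CC/C(C)=C/CCC#C[Si](C)(C)C | intermediate (not isolated)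
18 | tert-butyl{[(1S,3R)-2,2-dimethyl-4-methylidene-3-[(3E)-3-methyloct-3-en-7-yn-1-yl]cyclohexyl]oxy}dimethylsilane | C=C1CC[C@H](O[Si](C)(C)C(C)(C)C)C(C)(C)[C@@H]1CC/C(C)=C/CCC#C | intermediate
19 | formaldehyde (used as paraformaldehyde) | C=O | starting material
20 | [(1E,5E)-8-{(1R,3S)-3-[(tert-butyldimethylsilyl)oxy]-2,2-dimethyl-6-methylidenecyclohexyl}-2,6-dimethylocta-1,5-dien-1-yl]dimethylalane | C=C1CC[C@H](O[Si](C)(C)C(C)(C)C)C(C)(C)[C@@H]1CC/C(C)=C/CC/C(C)=C/[Al](C)C | intermediate (not isolated)
21 | (2E,6E)-9-{(1R,3S)-3-[(tert-butyldimethylsilyl)oxy]-2,2-dimethyl-6-methylidenecyclohexyl}-3,7-dimethylnona-2,6-dien-1-ol | C=C1CC[C@H](O[Si](C)(C)C(C)(C)C)C(C)(C)[C@@H]1CC/C(C)=C/CC/C(C)=C/CO | intermediate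
22 | (2E,6E)-9-{(1R,3S)-3-[(tert-butyldimethylsilyl)oxy]-2,2-dimethyl-6-methylidenecyclohexyl}-3,7-dimethylnona-2,6-dien-1-yl methyl carbonate | C=C1CC[C@H](O[Si](C)(C)C(C)(C)C)C(C)(C)[C@@H]1CC/C(C)=C/CC/C(C)=C/COC(=O)OC | intermediate
23 | 4-hydroxy-6-methyl-2H-pyran-2-one | Cc1cc(O)cc(=O)o1 | starting material
24 | 3-[(2E,6E)-9-{(1R,3S)-3-[(tert-butyldimethylsilyl)oxy]-2,2-dimethyl-6-methylidenecyclohexyl}-3,7-dimethylnona-2,6-dien-1-yl]-4-hydroxy-6-methyl-2H-pyran-2-one | C=C1CC[C@H](O[Si](C)(C)C(C)(C)C)C(C)(C)[C@@H]1CC/C(C)=C/CC/C(C)=C/Cc1c(O)cc(C)oc1=O | intermediate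
25 | sartorypyrone D, 4-hydroxy-3-[(2E,6E)-9-[(1R,3S)-3-hydroxy-2,2-dimethyl-6-methylidenecyclohexyl]-3,7-dimethylnona-2,6-dien-1-yl]-6-methyl-2H-pyran-2-one | C=C1CC[C@H](O)C(C)(C)[C@@H]1CC/C(C)=C/CC/C(C)=C/Cc1c(O)cc(C)oc1=O | target

Total step count: 13.
Longest linear sequence: 12 steps (steps 1, 2 and 4 to 13, counted from 1; step 3 is the side branch that supplies 5).

Steps most likely to fail

Step 4. The risk is insufficient enantioface discrimination, or sluggish conjugate addition and incomplete C-methylation, at a β-carbon flanked by the ketal and the α-methyl group. The fallback gives up catalyst control at C6 and moves the asymmetric event to the ketone reduction. It sets out from 3, 5 and 6: the same tandem addition–methylation is run with CuBr·SMe2 alone (no chiral ligand, THF, −40 °C, then 6 and DMPU) and should give, through the racemic magnesium enolate F1 (not isolated), the racemic ketone F2. Ketone F2 is then reduced to about half conversion with (R)-2-methyl-CBS-oxazaborolidine and catecholborane in toluene at −78 °C. Reagent control (quaternary flank against CH2 flank) and the substrate's own anti-to-chain preference coincide only for the 3S enantiomer, which should be reduced fastest and give alcohol 9, where the route is rejoined. The slow-reacting (3R)-ketone F3 and any trans alcohol are removed by chromatography.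

Step 12. The risk is attack of the pyronate at the substituted allyl terminus, O- or double allylation, or erosion of the C13=C14 geometry in the π-allyl intermediate. The fallback builds the pyrone ring onto the chain instead of attaching it. It sets out from alcohol 21: Appel bromination (CBr4, PPh3, CH2Cl2, 0 °C) should give the allylic bromide F4. Bromide F4 alkylates the sodium enolate of methyl acetoacetate (NaH, THF, 0 °C) by SN2 displacement to the keto ester F5. Double deprotonation of F5 (LiN(iPr)2, 2.2 equiv, THF, −78 °C) and acylation of the terminal carbon with N-methoxy-N-methylacetamide should give the diketo ester F6. DBU in refluxing toluene then lactonises F6 to the 4-hydroxy-2-pyrone, and the route is rejoined at 24.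

Step 2. The risk is hydrogenation that is too slow on the hindered, electron-poor alkene or that runs on past the enone. The fallback replaces hydrogen addition by conjugate hydride transfer. It sets out from 2: catalytic [(Ph3P)CuH]6 (3 mol%) with PhMe2SiH in toluene at rt should deliver hydride to the β-carbon of the unsubstituted enone, the α-methyl enone being the slower acceptor. The product is the silyl dienol ether F7, which cannot be reduced further. Cleavage of F7 with Bu4NF in wet THF returns the route to 3.

Further compounds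
F1 | step 4 | racemic bromomagnesium 4,4-dimethoxy-2-methyl-3-[4-(trimethylsilyl)but-3-yn-1-yl]cyclohex-1-en-1-olate | COC1(OC)CCC(O[Mg]Br)=C(C)C1CCC#C[Si](C)(C)C
F2 | step 4 | racemic 4,4-dimethoxy-2,2-dimethyl-3-[4-(trimethylsilyl)but-3-yn-1-yl]cyclohexan-1-one | COC1(OC)CCC(=O)C(C)(C)C1CCC#C[Si](C)(C)C
F3 | step 4 | (3R)-4,4-dimethoxy-2,2-dimethyl-3-[4-(trimethylsilyl)but-3-yn-1-yl]cyclohexan-1-one | COC1(OC)CCC(=O)C(C)(C)[C@H]1CCC#C[Si](C)(C)C
F4 | step 12 | tert-butyl{[(1S,3R)-3-[(3E,7E)-9-bromo-3,7-dimethylnona-3,7-dien-1-yl]-2,2-dimethyl-4-methylidenecyclohexyl]oxy}dimethylsilane | C=C1CC[C@H](O[Si](C)(C)C(C)(C)C)C(C)(C)[C@@H]1CC/C(C)=C/CC/C(C)=C/CBr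
F5 | step 12 | methyl (4E,8E)-2-acetyl-11-{(1R,3S)-3-[(tert-butyldimethylsilyl)oxy]-2,2-dimethyl-6-methylidenecyclohexyl}-5,9-dimethylundeca-4,8-dienoate | C=C1CC[C@H](O[Si](C)(C)C(C)(C)C)C(C)(C)[C@@H]1CC/C(C)=C/CC/C(C)=C/CC(C(C)=O)C(=O)OC
F6 | step 12 | methyl (4E,8E)-11-{(1R,3S)-3-[(tert-butyldimethylsilyl)oxy]-2,2-dimethyl-6-methylidenecyclohexyl}-5,9-dimethyl-2-(3-oxobutanoyl)undeca-4,8-dienoate | C=C1CC[C@H](O[Si](C)(C)C(C)(C)C)C(C)(C)[C@@H]1CC/C(C)=C/CC/C(C)=C/CC(C(=O)CC(C)=O)C(=O)OC
F7 | step 2 | [(4,4-dimethoxy-6-methylcyclohexa-1,5-dien-1-yl)oxy]dimethyl(phenyl)silane | COC1(OC)CC=C(O[Si](C)(C)c2ccccc2)C(C)=C1
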